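**Retrosynthetic overview**
- The five-membered lactone is made last: freeing O6 in a bridged six-membered lactone (closed on O5) triggers an O5→O6 acyl shift and releases the C5 hydroxyl; the tiglate is put on C8 just before.
- Key step: a radical C7–C8 macrocyclisation. An α-hydroxyalkyl radical at C8 adds to the enoate of the six-membered lactone and expels sulfinate; this closes the ten-membered ring, sets C7 and C8 and creates the exocyclic methylene.
- The Z,Z-dienone chain comes from Nozaki–Hiyama–Kishi coupling of a Z-alkenyl iodide with the lactol of 4-methyl-5,6-dihydro-2H-pyran-2-one (its ring fixes the second Z geometry), then allylic oxidation.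
- The six-membered lactone comes from ring-closing metathesis of an acrylate carrying the allyl sulfone; C5 and C6 are set by an anti-selective asymmetric (silyloxy)allylboration of (Z)-3-iodo-2-methylacrolein.
- Ring order: six-membered lactone, then ten-membered carbocycle, then five-membered lactone.

Assumption and locants: the target is taken exactly as the given SMILES, (5S,6R,7R,8S), both ring enone double bonds Z, tiglate E; germacrane-type locants are used (ring C1–C10; C11/C12/C13 = lactone α-carbon, carbonyl, exocyclic CH2; C14/C15 = methyls on C10/C4).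

**Step 1**
Reactants: 1 prop-2-yn-1-ol
Product: 3 (Z)-3-iodo-2-methylprop-2-en-1-ol, via alkenylmagnesium alkoxide 2 (not isolated)
Conditions: MeMgBr (2.5 equiv), CuI (10 mol %), THF/Et2O, −10 °C to rt; then I2, −78 to 0 °C
Reagents that add atoms: methylmagnesium bromide C[Mg]Br; iodine II
Why: Copper-catalysed anti-carbomagnesiation of the propargylic alkoxide puts methyl on C4 and magnesium on C3 cis to the CH2O group through a five-membered chelate, and iodinolysis with retention gives the Z-iodoalkene.

**Step 2**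
Reactants: 3 (Z)-3-iodo-2-methylprop-2-en-1-ol
Product: 4 (Z)-3-iodo-2-methylprop-2-enal
Conditions: activated MnO2 (15 equiv), CH2Cl2, rt, dark; used at once
Reagents that add atoms: none
Why: Neutral allylic oxidation with MnO2 gives the enal without Z/E isomerisation of the β-iodoalkene.

**Step 3**
Reactants: 1 prop-2-yn-1-ol
Product: 5 tert-butyldimethyl(prop-2-yn-1-yloxy)silane
Conditions: TBSCl, imidazole, CH2Cl2, 0 °C to rt
Reagents that add atoms: tert-butyldimethylsilyl chloride CC(C)(C)[Si](C)(C)Cl
Why: Standard silylation; this silyl group becomes the O6 protecting group that is removed in the last step.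

**Step 4**
Reactants: 5 tert-butyldimethyl(prop-2-yn-1-yloxy)silane
Product: 6 (E)-tert-butyldimethyl{[3-(4,4,5,5-tetramethyl-1,3,2-dioxaborolan-2-yl)prop-2-en-1-yl]oxy}silane
Conditions: pinacolborane (1.1 equiv), Cp2Zr(H)Cl (5 mol %), Et3N (10 mol %), neat, 60 °C
Reagents that add atoms: pinacolborane [H]B1OC(C)(C)C(C)(C)O1
Why: Zirconocene-hydride-catalysed syn-hydroboration of the terminal alkyne gives the (E)-alkenylboronate with boron at the terminus.

**Step 5**
Reactants: 6 (E)-3-silyloxyprop-1-enylboronate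
Product: 7 (E)-tert-butyldimethyl{[3-(4,4,5,5-tetramethyl-1,3,2-dioxaborolan-2-yl)prop-1-en-1-yl]oxy}silane
Conditions: [Ir(cod)(PPh2Me)2]PF6 (2 mol %, pre-activated with H2), THF, rt
Reagents that add atoms: none
Why: Iridium-hydride double-bond migration (allyl silyl ether to silyl enol ether isomerisation) gives the γ-silyloxyallylboronate, E-selective with a bulky silyl group.

**Step 6**
Reactants: 4 (Z)-3-iodo-2-methylprop-2-enal; 7 (E)-γ-silyloxyallylboronate
Product: 8 (1Z,3S,4R)-4-[(tert-butyldimethylsilyl)oxy]-1-iodo-2-methylhexa-1,5-dien-3-ol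
Conditions: (R)-TRIP [(R)-3,3'-bis(2,4,6-triisopropylphenyl)-1,1'-binaphthyl-2,2'-diyl hydrogen phosphate] (5 mol %), 4 Å molecular sieves, toluene, −30 °C; aq. NaHCO3 work-up
Reagents that add atoms: none
Why: Chiral-phosphoric-acid-catalysed allylboration through a closed chair transition state: the E-boronate places OTBS equatorial and gives the anti (erythro) C5/C6 pair, and the (R)-acid is assigned Re-face attack on the aldehyde by analogy with simple aryl and alkenyl aldehydes, which sets 5S and hence 6R.

**Step 7**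
Reactants: 9 2-(bromomethyl)prop-2-enoic acid
Product: 10 2-[(phenylsulfonyl)methyl]prop-2-enoic acid
Conditions: PhSO2Na (1.3 equiv), MeOH, reflux; then aq. HCl
Reagents that add atoms: sodium benzenesulfinate [Na+].[O-]S(=O)c1ccccc1
Why: S-alkylation of sulfinate by the allylic bromide (SN2/SN2′) gives the allyl sulfone that later acts as the radical leaving group and survives the chromium and metathesis steps.

**Step 8**
Reactants: 8 anti silyloxy dienol; 10 2-[(phenylsulfonyl)methyl]prop-2-enoic acid
Product: 11 (1Z,3S,4R)-4-[(tert-butyldimethylsilyl)oxy]-1-iodo-2-methylhexa-1,5-dien-3-yl 2-[(phenylsulfonyl)methyl]prop-2-enoate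
Conditions: DCC (1.3 equiv), DMAP (10 mol %), CH2Cl2, 0 °C to rt
Reagents that add atoms: none
Why: Steglich esterification of the free C5 hydroxyl; no stereocentre is touched.

**Step 9**
Reactants: 11 sulfonyl acrylate ester
Product: 12 (5R,6S)-5-[(tert-butyldimethylsilyl)oxy]-6-[(Z)-1-iodoprop-1-en-2-yl]-3-[(phenylsulfonyl)methyl]-5,6-dihydro-2H-pyran-2-one
Conditions: second-generation Grubbs catalyst (5 mol %), toluene (0.005 M), 80 °C
Reagents that add atoms: none
Why: Ring-closing metathesis of the acrylate with the vinyl group closes the α,β-unsaturated six-membered lactone (C7=C11); the trisubstituted iodoalkene is inert, and the anti C5/C6 pair becomes the trans-5,6 arrangement.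

**Step 10**
Reactants: 13 4-methyl-5,6-dihydro-2H-pyran-2-one
Product: 14 4-methyl-5,6-dihydro-2H-pyran-2-ol
Conditions: i-Bu2AlH (1.1 equiv), CH2Cl2, −78 °C; aq. potassium sodium tartrate
Reagents that add atoms: none
Why: 1,2-Reduction of the lactone carbonyl stops at the lactol, whose ring holds the future C1=C10 double bond in the Z geometry.

**Step 11**
Reactants: 12 iodoalkenyl lactone; 14 lactol (2.5 equiv)
Product: 16 (5R,6S)-5-[(tert-butyldimethylsilyl)oxy]-6-[(2Z,5Z)-4,8-dihydroxy-6-methylocta-2,5-dien-2-yl]-3-[(phenylsulfonyl)methyl]-5,6-dihydro-2H-pyran-2-one (C2 carbinol epimers), via open-chain hydroxy enal 15 (not isolated)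
Conditions: CrCl2 (6 equiv), NiCl2 (2 mol %), DMSO/THF, rt
Reagents that add atoms: none
Why: Nozaki–Hiyama–Kishi coupling: the alkenylchromium species forms from the β,β-disubstituted iodide with retention of Z geometry, adds 1,2 to the enal tautomer of the lactol and tolerates lactone, sulfone and free hydroxyl; the new C2 carbinol centre is erased in the next step.

**Step 12**
Reactants: 16 dienediol
Product: 17 (5R,6S)-5-[(tert-butyldimethylsilyl)oxy]-6-[(2Z,5Z)-8-hydroxy-6-methyl-4-oxoocta-2,5-dien-2-yl]-3-[(phenylsulfonyl)methyl]-5,6-dihydro-2H-pyran-2-one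
Conditions: MnO2 (20 equiv), CH2Cl2, rt, dark
Reagents that add atoms: none
Why: MnO2 oxidises only the doubly allylic C2 alcohol to the cross-conjugated Z,Z-dienone and leaves the primary homoallylic alcohol (17 equilibrates with its six-membered hemiketal).

**Step 13 (key step)**
Reactants: 17 hydroxy dienone
Product: 18 (5S,6R,7R,8S)-6-[(tert-butyldimethylsilyl)oxy]-8-hydroxy-2-oxogermacra-1(10)Z,3Z,11(13)-trien-12,5-olide
Conditions: [Ir(dF(CF3)ppy)2(dtbbpy)]PF6 (2 mol %), quinuclidine (20 mol %), Bu4N[H2PO4] (30 mol %), K2HPO4 (1.5 equiv), degassed MeCN (0.002 M), 450 nm LEDs, rt; neutral work-up at 0 °C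
Reagents that add atoms: none
Why: Proposed new method: the quinuclidinium radical cation formed by the excited photocatalyst abstracts the hydridic, phosphate-hydrogen-bonded C8–H of the primary alcohol, the nucleophilic α-hydroxyalkyl radical adds to C7 of the lactone enoate to close the ten-membered ring (the seven-atom dienone bridge from C5 can only reach the C7 face cis to C5, which is also anti to the C6 silyloxy group, so 7R follows, and 8S is expected because the radical's hydroxyl avoids the position flanked by C6 and C11), and the adduct radical expels benzenesulfinyl radical (reduced to sulfinate by the reduced photocatalyst) to leave the exocyclic methylene; the closest known chemistry is photoredox hydrogen-atom-transfer α-alkylation of alcohols with acrylates combined with addition–fragmentation allylation by allyl sulfones.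

**Step 14**
Reactants: 18 macrocyclic alcohol; 19 (E)-2-methylbut-2-enoyl chloride (tigloyl chloride)
Product: 20 (5S,6R,7R,8S)-6-[(tert-butyldimethylsilyl)oxy]-8-[(E)-2-methylbut-2-enoyloxy]-2-oxogermacra-1(10)Z,3Z,11(13)-trien-12,5-olide
Conditions: 19 (3 equiv), pyridine (5 equiv), DMAP (10 mol %), CH2Cl2, −20 to 0 °C
Reagents that add atoms: none
Why: Acylation of the only free hydroxyl with retention at C8; the weak base and low temperature are chosen to avoid vinylogous β-elimination of the C8 oxygen and migration of the lactone to O8.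

**Step 15**
Reactants: 20 silyl-protected tiglate
Product: 22 (5S,6R,7R,8S)-5-hydroxy-8-[(E)-2-methylbut-2-enoyloxy]-2-oxogermacra-1(10)Z,3Z,11(13)-trien-12,6-olide (target), via desilylated six-membered lactone 21 (not isolated)
Conditions: HF·pyridine, pyridine, THF, 0 °C to rt; then PPTS (cat.), CH2Cl2, rt if the acyl shift is incomplete
Reagents that add atoms: none
Why: Desilylation frees the C6 hydroxyl, which attacks the neighbouring lactone carbonyl (intramolecular transesterification, δ- to γ-lactone) to give the cis-fused five-membered lactone and release the C5 hydroxyl; no stereocentre changes.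

**Compound list**
1 | prop-2-yn-1-ol | C#CCO | starting material
2 | bromomagnesium (Z)-3-(bromomagnesio)-2-methylprop-2-en-1-olate | Br[Mg]OC/C(C)=C\[Mg]Br | intermediate
3 | (Z)-3-iodo-2-methylprop-2-en-1-ol | OC/C(C)=C\I | intermediate
4 | (Z)-3-iodo-2-methylprop-2-enal | O=C/C(C)=C\I | intermediate
5 | tert-butyldimethyl(prop-2-yn-1-yloxy)silane | C#CCO[Si](C)(C)C(C)(C)C | intermediate
6 | (E)-tert-butyldimethyl{[3-(4,4,5,5-tetramethyl-1,3,2-dioxaborolan-2-yl)prop-2-en-1-yl]oxy}silane | CC(C)(C)[Si](C)(C)OC/C=C/B1OC(C)(C)C(C)(C)O1 | intermediate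
7 | (E)-tert-butyldimethyl{[3-(4,4,5,5-tetramethyl-1,3,2-dioxaborolan-2-yl)prop-1-en-1-yl]oxy}silane | CC(C)(C)[Si](C)(C)O/C=C/CB1OC(C)(C)C(C)(C)O1 | intermediate
8 | (1Z,3S,4R)-4-[(tert-butyldimethylsilyl)oxy]-1-iodo-2-methylhexa-1,5-dien-3-ol | I/C=C(/C)[C@H](O)[C@H](O[Si](C)(C)C(C)(C)C)C=C | intermediate
9 | 2-(bromomethyl)prop-2-enoic acid | C=C(CBr)C(=O)O | starting material
10 | 2-[(phenylsulfonyl)methyl]prop-2-enoic acid | C=C(CS(=O)(=O)c1ccccc1)C(=O)O | intermediate
11 | (1Z,3S,4R)-4-[(tert-butyldimethylsilyl)oxy]-1-iodo-2-methylhexa-1,5-dien-3-yl 2-[(phenylsulfonyl)methyl]prop-2-enoate | I/C=C(/C)[C@H](OC(=O)C(=C)CS(=O)(=O)c1ccccc1)[C@H](O[Si](C)(C)C(C)(C)C)C=C | intermediate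
12 | (5R,6S)-5-[(tert-butyldimethylsilyl)oxy]-6-[(Z)-1-iodoprop-1-en-2-yl]-3-[(phenylsulfonyl)methyl]-5,6-dihydro-2H-pyran-2-one (trans) | I/C=C(/C)[C@@H]1OC(=O)C(CS(=O)(=O)c2ccccc2)=C[C@H]1O[Si](C)(C)C(C)(C)C | intermediate
13 | 4-methyl-5,6-dihydro-2H-pyran-2-one | CC1=CC(=O)OCC1 | starting material
14 | 4-methyl-5,6-dihydro-2H-pyran-2-ol (racemic lactol) | CC1=CC(O)OCC1 | intermediate
15 | (Z)-5-hydroxy-3-methylpent-2-enal (open tautomer of 14) | O=C/C=C(/C)CCO | intermediate
16 | (5R,6S)-5-[(tert-butyldimethylsilyl)oxy]-6-[(2Z,5Z)-4,8-dihydroxy-6-methylocta-2,5-dien-2-yl]-3-[(phenylsulfonyl)methyl]-5,6-dihydro-2H-pyran-2-one, mixture of epimers at the C2 carbinol | OCC/C(C)=C\C(O)/C=C(/C)[C@@H]1OC(=O)C(CS(=O)(=O)c2ccccc2)=C[C@H]1O[Si](C)(C)C(C)(C)C | intermediate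
17 | (5R,6S)-5-[(tert-butyldimethylsilyl)oxy]-6-[(2Z,5Z)-8-hydroxy-6-methyl-4-oxoocta-2,5-dien-2-yl]-3-[(phenylsulfonyl)methyl]-5,6-dihydro-2H-pyran-2-one | OCC/C(C)=C\C(=O)/C=C(/C)[C@@H]1OC(=O)C(CS(=O)(=O)c2ccccc2)=C[C@H]1O[Si](C)(C)C(C)(C)C | intermediate
18 | (5S,6R,7R,8S)-6-[(tert-butyldimethylsilyl)oxy]-8-hydroxy-2-oxogermacra-1(10)Z,3Z,11(13)-trien-12,5-olide (ten-membered ring bridged C5 to C7 by the six-membered α-methylene lactone) | C=C1C(=O)O[C@H]2/C(C)=C\C(=O)/C=C(/C)C[C@H](O)[C@@H]1[C@H]2O[Si](C)(C)C(C)(C)C | intermediate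
19 | (E)-2-methylbut-2-enoyl chloride (tigloyl chloride) | C/C=C(\C)C(=O)Cl | starting material
20 | (5S,6R,7R,8S)-6-[(tert-butyldimethylsilyl)oxy]-8-[(E)-2-methylbut-2-enoyloxy]-2-oxogermacra-1(10)Z,3Z,11(13)-trien-12,5-olide | C=C1C(=O)O[C@H]2/C(C)=C\C(=O)/C=C(/C)C[C@H](OC(=O)/C(C)=C/C)[C@@H]1[C@H]2O[Si](C)(C)C(C)(C)C | intermediate
21 | 6-hydroxy analogue of 20 (12,5-olide, free C6–OH, same spatial arrangement at C5–C8) | C=C1C(=O)O[C@H]2/C(C)=C\C(=O)/C=C(/C)C[C@H](OC(=O)/C(C)=C/C)[C@@H]1[C@H]2O | intermediate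
22 | (5S,6R,7R,8S)-5-hydroxy-8-[(E)-2-methylbut-2-enoyloxy]-2-oxogermacra-1(10)Z,3Z,11(13)-trien-12,6-olide (CNP0230565.3) | C=C1C(=O)O[C@@H]2[C@H]1[C@@H](OC(=O)/C(C)=C/C)C/C(C)=C\C(=O)/C=C(/C)[C@@H]2O | target

**Totals**
Total steps: 15. Longest linear sequence: 11 steps (steps 3, 4, 5, 6, 8, 9, 11, 12, 13, 14, 15 from prop-2-yn-1-ol).

**Three steps most likely to fail**

Step 13 (radical macrocyclisation). The risks are:
- hydrogen abstraction at other allylic or α-oxy C–H bonds;
- sensitised Z/E isomerisation of the dienone;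
- seven-membered closure of the C8 radical onto C4;
- intermolecular addition;
- attack of the new C8 hydroxyl on the lactone carbonyl.

The fallback sets out from 17 and returns at 18. The primary hydroxyl of 17 is silylated with (2-bromophenyl)chlorodimethylsilane (imidazole, CH2Cl2) to give the (2-bromophenyl)dimethylsilyl ether of 17 F1. Slow addition of Bu3SnH/AIBN (benzene, 80 °C, 0.002 M) forms the aryl radical, which moves the radical site to C8 by 1,5-hydrogen transfer. The α-silyloxy radical then cyclises onto C7 with loss of benzenesulfinyl radical (chain carried by Bu3SnH) to give the macrocyclic 8-O-dimethylphenylsilyl ether of 18 F2. Its labile arylsilyl ether is cleaved selectively (HF·pyridine, THF, −20 °C) to give 18.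

Step 14 (esterification with retention). It inherits the least secure stereocentre (C8) and must outrun base-induced elimination and lactone migration. The fallback sets out from 17 and returns at 20. If step 13 gives mainly the C8 epimer of 18, the (8R)-alcohol F3, the ester is made with inversion: Mitsunobu reaction of F3 with tiglic acid (PPh3, diisopropyl azodicarboxylate, toluene, 0 °C to rt) gives 20 directly.

Step 15 (desilylation and acyl shift). The hindered silyl ether may be slow to cleave, the δ- to γ-lactone shift may stall, or the tiglate may migrate. The fallback sets out from 20 and returns at 22. Compound 20 is desilylated with buffered HF·pyridine and 21 is isolated. Its lactone is opened with Me3SnOH (1,2-dichloroethane, 60 °C; aq. HCl work-up) to the 5,6-dihydroxy seco acid F4. The five-membered lactone is then closed under kinetic control (PPTS cat., CH2Cl2, rt) to give 22.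

Further compounds
F1 | step 13 | (2-bromophenyl)dimethylsilyl ether of 17 (on the primary C8 oxygen) | Brc1ccccc1[Si](C)(C)OCC/C(C)=C\C(=O)/C=C(/C)[C@@H]2OC(=O)C(CS(=O)(=O)c3ccccc3)=C[C@H]2O[Si](C)(C)C(C)(C)C
F2 | step 13 | 8-O-dimethylphenylsilyl ether of 18 | C=C1C(=O)O[C@H]2/C(C)=C\C(=O)/C=C(/C)C[C@H](O[Si](C)(C)c3ccccc3)[C@@H]1[C@H]2O[Si](C)(C)C(C)(C)C
F3 | step 14 | (5S,6R,7R,8R)-6-[(tert-butyldimethylsilyl)oxy]-8-hydroxy-2-oxogermacra-1(10)Z,3Z,11(13)-trien-12,5-olide (C8 epimer of 18) | C=C1C(=O)O[C@H]2/C(C)=C\C(=O)/C=C(/C)C[C@@H](O)[C@@H]1[C@H]2O[Si](C)(C)C(C)(C)C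
F4 | step 15 | 5,6-dihydroxy-8-[(E)-2-methylbut-2-enoyloxy]-2-oxogermacra-1(10)Z,3Z,11(13)-trien-12-oic acid (seco acid of 21 and 22) | C=C(C(=O)O)[C@@H]1[C@@H](OC(=O)/C(C)=C/C)C/C(C)=C\C(=O)/C=C(/C)[C@H](O)[C@@H]1O
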